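**Plan**

- Retrosynthesis: the five benzyl ethers come off last. The flavonol is cut back through C3 hydroxylation and pyranone closure to a chalcone, i.e. to a C4 aldehyde of the benzofuran and a protected phloroacetophenone. The benzofuran benzene ring is cut at C3a–C7a and C4–C5, then at C4–CO2Me, C6–C7, O1–C7a and C2–C3.
- Enabling feature: benzene ring B (C3a, C4, C5, C6, C7, C7a) is substituted at four neighbouring positions (chromone carbon at C4, C3 at C3a, O1 at C7a, OH at C7) and is fused to dihydrofuran ring D (O1, C2, C3, C3a, C7a) along C3a–C7a. The three atoms O1–C2–C3 can therefore tether a 1-alkoxy-2-silyloxybutadiene (C7a, C7, C6, C5) to an ynoate (C3a, C4).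
- Forward: C2–C3 is joined first (allenylzinc addition). The chain then grows by O-alkylation (O1–C7a), vinyl addition (C7–C6), enol silylation and alkyne carboxylation. Rings B and D close together in one cycloaddition/aromatisation; the chromone ring closes afterwards and is hydroxylated at C3.
- Stereochemistry: C3 comes from an (R)-propargylic mesylate (asymmetric transfer hydrogenation) by chirality transfer through the allenylzinc. C2 comes from the anti-selective cyclic addition to the aldehyde. The anti pair maps onto the trans (2R,3S) ring and no later step breaks a bond at either centre.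

Key step: step 11

Assumption: benzofuran numbering is used for the target, and the ynone reduction and the allenylzinc addition are taken to follow their usual course (alkynyl group in the aryl position of the hydrogen-transfer model; anti SN2' palladation, retentive transmetalation, cyclic SE2' addition).

**Route**

Step 1
Reactants: 1 (benzyloxy)acetaldehyde; 2 trimethylsilylacetylene
Product: 4 rac-1-(benzyloxy)-4-(trimethylsilyl)but-3-yn-2-ol, via lithium (trimethylsilyl)acetylide 3 (not isolated)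
Conditions: 2, n-BuLi, THF, −78 °C; then 1, −78 to 0 °C; aq. NH4Cl
Reagents that add atoms: none
Why: 1,2-addition of a lithium acetylide to an aldehyde is routine, and the carbinol configuration is irrelevant because the next step oxidises it.

Step 2
Reactants: 4 rac-1-(benzyloxy)-4-(trimethylsilyl)but-3-yn-2-ol
Product: 5 1-(benzyloxy)-4-(trimethylsilyl)but-3-yn-2-one
Conditions: Dess–Martin periodinane, CH2Cl2, rt
Reagents that add atoms: none
Why: Dess–Martin oxidation of a secondary propargylic alcohol should give the ynone without touching the benzyl ether or the C–Si bond.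

Step 3
Reactants: 5 1-(benzyloxy)-4-(trimethylsilyl)but-3-yn-2-one
Product: 6 (2R)-1-(benzyloxy)-4-(trimethylsilyl)but-3-yn-2-ol
Conditions: RuCl[(S,S)-TsDPEN](p-cymene) (1 mol %), i-PrOH, rt
Reagents that add atoms: none
Why: Noyori asymmetric transfer hydrogenation of an ynone, in which the alkynyl group takes the aryl position of the transition state, so the (S,S) catalyst should give the (R)-alcohol (the spatial analogue of (S)-4-silylbut-3-yn-2-ols; the descriptor changes only because CH2OBn outranks the alkynyl carbon).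

Step 4
Reactants: 6 (2R)-1-(benzyloxy)-4-(trimethylsilyl)but-3-yn-2-ol
Product: 7 (2R)-1-(benzyloxy)-4-(trimethylsilyl)but-3-yn-2-yl methanesulfonate
Conditions: MsCl, Et3N, CH2Cl2, −78 °C
Reagents that add atoms: methanesulfonyl chloride, CS(=O)(=O)Cl
Why: O-sulfonylation breaks no bond at the stereocentre, so the configuration is retained.

Step 5
Reactants: 7 (2R)-1-(benzyloxy)-4-(trimethylsilyl)but-3-yn-2-yl methanesulfonate; 8 4-(benzyloxy)-3-methoxybenzaldehyde
Product: 10 (1R,2S)-1-[4-(benzyloxy)-3-methoxyphenyl]-2-[(benzyloxy)methyl]-4-(trimethylsilyl)but-3-yn-1-ol, via allenylzinc reagent 9 (not isolated)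
Conditions: Pd(OAc)2 (5 mol %), PPh3 (5 mol %), Et2Zn (3 equiv), THF, −78 to −20 °C; aq. NH4Cl
Reagents that add atoms: none
Why: Marshall propargylation, in which zerovalent palladium displaces the mesylate in anti SN2' fashion, exchange with zinc keeps the allene axis, and the cyclic SE2' addition of the (aR)-allenylzinc to the aldehyde sets C3 by chirality transfer from the mesylate and C2 by the anti preference of a transition state in which the aryl group avoids the CH2OBn substituent.

Step 6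
Reactants: 10 (1R,2S)-1-[4-(benzyloxy)-3-methoxyphenyl]-2-[(benzyloxy)methyl]-4-(trimethylsilyl)but-3-yn-1-ol
Product: 11 (1R,2S)-1-[4-(benzyloxy)-3-methoxyphenyl]-2-[(benzyloxy)methyl]but-3-yn-1-ol
Conditions: K2CO3, MeOH, rt
Reagents that add atoms: none
Why: methoxide-induced protodesilylation of an alkynylsilane is mild and leaves both stereocentres untouched.

Step 7
Reactants: 11 (1R,2S)-1-[4-(benzyloxy)-3-methoxyphenyl]-2-[(benzyloxy)methyl]but-3-yn-1-ol
Product: 13 2-{(1R,2S)-1-[4-(benzyloxy)-3-methoxyphenyl]-2-[(benzyloxy)methyl]but-3-yn-1-yloxy}-N-methoxy-N-methylacetamide, via sodium alkoxide 12 (not isolated)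
Conditions: NaH (1.1 equiv), THF, 0 °C; then BrCH2C(O)N(OMe)Me, Bu4NI (cat.), 0 °C to rt
Reagents that add atoms: 2-bromo-N-methoxy-N-methylacetamide, CON(C)C(=O)CBr
Why: Williamson etherification in which one equivalent of hydride deprotonates the alcohol in preference to the alkyne C–H, and the C2–O bond is not broken, so the configuration is kept.

Step 8
Reactants: 13 2-{(1R,2S)-1-[4-(benzyloxy)-3-methoxyphenyl]-2-[(benzyloxy)methyl]but-3-yn-1-yloxy}-N-methoxy-N-methylacetamide
Product: 14 1-{(1R,2S)-1-[4-(benzyloxy)-3-methoxyphenyl]-2-[(benzyloxy)methyl]but-3-yn-1-yloxy}but-3-en-2-one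
Conditions: CH2=CHMgBr (3 equiv), THF, −78 to 0 °C; inverse quench into cold 1 M HCl
Reagents that add atoms: vinylmagnesium bromide, C=C[Mg]Br
Why: Weinreb ketone synthesis, in which the chelated tetrahedral adduct prevents over-addition, excess Grignard reagent at most deprotonates the alkyne reversibly, and the cold acidic quench protonates the released amine before it can add to the enone.

Step 9
Reactants: 14 1-{(1R,2S)-1-[4-(benzyloxy)-3-methoxyphenyl]-2-[(benzyloxy)methyl]but-3-yn-1-yloxy}but-3-en-2-one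
Product: 15 (1Z)-1-{(1R,2S)-1-[4-(benzyloxy)-3-methoxyphenyl]-2-[(benzyloxy)methyl]but-3-yn-1-yloxy}-2-(tert-butyldimethylsilyloxy)buta-1,3-diene
Conditions: TBSOTf, Et3N, CH2Cl2, −78 to 0 °C; Et3N-deactivated silica
Reagents that add atoms: tert-butyldimethylsilyl trifluoromethanesulfonate, CC(C)(C)[Si](C)(C)OS(=O)(=O)C(F)(F)F
Why: soft enolisation and O-silylation of a vinyl ketone (the standard route to 2-silyloxydienes) can only occur toward the O–CH2 group, and the favoured O,O-cis (Z) enol ether puts the tether oxygen trans to the vinyl group, i.e. outward on the s-cis diene.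

Step 10
Reactants: 15 (1Z)-1-{(1R,2S)-1-[4-(benzyloxy)-3-methoxyphenyl]-2-[(benzyloxy)methyl]but-3-yn-1-yloxy}-2-(tert-butyldimethylsilyloxy)buta-1,3-diene
Product: 17 methyl (4S,5R)-5-[4-(benzyloxy)-3-methoxyphenyl]-4-[(benzyloxy)methyl]-5-{[(1Z)-2-(tert-butyldimethylsilyloxy)buta-1,3-dien-1-yl]oxy}pent-2-ynoate, via lithium acetylide 16 (not isolated)
Conditions: n-BuLi (1.05 equiv), THF, −78 °C; then ClCO2Me, −78 to −30 °C; cold aq. NH4Cl
Reagents that add atoms: methyl chloroformate, COC(=O)Cl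
Why: C-acylation of a lithium acetylide with a chloroformate, in which the tert-butyldimethylsilyl dienol ether tolerates n-BuLi at −78 °C and the cold quench protects the propargylic C–H of the new ynoate.

Step 11
Reactants: 17 methyl (4S,5R)-5-[4-(benzyloxy)-3-methoxyphenyl]-4-[(benzyloxy)methyl]-5-{[(1Z)-2-(tert-butyldimethylsilyloxy)buta-1,3-dien-1-yl]oxy}pent-2-ynoate
Product: 19 methyl (2R,3S)-2-[4-(benzyloxy)-3-methoxyphenyl]-3-[(benzyloxy)methyl]-7-(tert-butyldimethylsilyloxy)-2,3-dihydro-1-benzofuran-4-carboxylate, via cyclohexadiene cycloadduct 18 (not isolated)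
Conditions: PhMe (0.01 M), BHT (cat.), 110 °C; then DDQ (1.1 equiv), 0 °C to rt
Reagents that add atoms: none
Why: On heating, the electron-rich diene (C7a, C7, C6, C5) and the tethered ynoate (C3a, C4) undergo a concerted, asynchronous [4+2] cycloaddition that forms C3a–C7a and C4–C5, and DDQ then takes hydride from the doubly allylic, oxygen-bearing C7a–H (or from C5–H2) and a proton from the other site to give the arene. The closest known reaction type is the type 1 intramolecular Diels–Alder reaction of 2-silyloxydienes with tethered alkynoates followed by quinone dehydrogenation of the 1,4-cyclohexadiene. Five-membered ring D closes in the fused mode through the three-atom tether O1–C2–C3 as C3a–C7a forms, and six-membered ring B closes through the same two new bonds. No stereocentre is created in the product, because the transient C7a centre of 18 is erased on aromatisation and C2 and C3 are spectators. The step needs the tether-outward (1Z) enol ether geometry, secured in step 9, and a regiochemistry that places O7 para to the C4 ester, which the tether enforces and the polarity supports (silyl enol ether terminus C7a to the ynoate beta carbon C3a). It also needs DDQ to attack the cyclohexadiene and not the benzylic ethers, which the much weaker doubly allylic C–H bonds of 18 and one equivalent of oxidant at 0 °C should secure.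

Step 12
Reactants: 19 methyl (2R,3S)-2-[4-(benzyloxy)-3-methoxyphenyl]-3-[(benzyloxy)methyl]-7-(tert-butyldimethylsilyloxy)-2,3-dihydro-1-benzofuran-4-carboxylate
Product: 21 methyl (2R,3S)-7-(benzyloxy)-2-[4-(benzyloxy)-3-methoxyphenyl]-3-[(benzyloxy)methyl]-2,3-dihydro-1-benzofuran-4-carboxylate, via caesium phenoxide 20 (not isolated)
Conditions: CsF (2 equiv), BnBr (1.5 equiv), DMF, rt
Reagents that add atoms: benzyl bromide, BrCc1ccccc1
Why: fluoride cleavage of an aryl silyl ether with in situ Williamson benzylation of the phenoxide is a known one-pot exchange and gives an O7 group that survives the later hydroxide step.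

Step 13
Reactants: 21 methyl (2R,3S)-7-(benzyloxy)-2-[4-(benzyloxy)-3-methoxyphenyl]-3-[(benzyloxy)methyl]-2,3-dihydro-1-benzofuran-4-carboxylate
Product: 22 {(2R,3S)-7-(benzyloxy)-2-[4-(benzyloxy)-3-methoxyphenyl]-3-[(benzyloxy)methyl]-2,3-dihydro-1-benzofuran-4-yl}methanol
Conditions: i-Bu2AlH (2.5 equiv), CH2Cl2, −78 to 0 °C; aq. potassium sodium tartrate
Reagents that add atoms: none
Why: hydride reduction of an aryl ester to the benzylic alcohol is reliable and leaves ethers and both stereocentres alone.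

Step 14
Reactants: 22 {(2R,3S)-7-(benzyloxy)-2-[4-(benzyloxy)-3-methoxyphenyl]-3-[(benzyloxy)methyl]-2,3-dihydro-1-benzofuran-4-yl}methanol
Product: 23 (2R,3S)-7-(benzyloxy)-2-[4-(benzyloxy)-3-methoxyphenyl]-3-[(benzyloxy)methyl]-2,3-dihydro-1-benzofuran-4-carbaldehyde
Conditions: MnO2 (excess), CH2Cl2, rt
Reagents that add atoms: none
Why: MnO2 oxidises primary benzylic alcohols to aldehydes under neutral conditions without over-oxidation.

Step 15
Reactants: 24 1-(2,4,6-trihydroxyphenyl)ethanone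
Product: 25 1-[2,4-bis(benzyloxy)-6-hydroxyphenyl]ethanone
Conditions: BnBr (2.1 equiv), K2CO3, DMF, rt
Reagents that add atoms: benzyl bromide, BrCc1ccccc1
Why: Williamson benzylation with two equivalents should stop at the bis-ether, because the second ortho hydroxyl is deactivated by its hydrogen bond to the carbonyl group.

Step 16
Reactants: 23 (2R,3S)-7-(benzyloxy)-2-[4-(benzyloxy)-3-methoxyphenyl]-3-[(benzyloxy)methyl]-2,3-dihydro-1-benzofuran-4-carbaldehyde; 25 1-[2,4-bis(benzyloxy)-6-hydroxyphenyl]ethanone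
Product: 26 (2E)-1-[2,4-bis(benzyloxy)-6-hydroxyphenyl]-3-{(2R,3S)-7-(benzyloxy)-2-[4-(benzyloxy)-3-methoxyphenyl]-3-[(benzyloxy)methyl]-2,3-dihydro-1-benzofuran-4-yl}prop-2-en-1-one
Conditions: KOH (excess), EtOH/THF, rt
Reagents that add atoms: none
Why: Claisen–Schmidt condensation of a non-enolisable aryl aldehyde with a 2-hydroxyacetophenone gives the (E)-chalcone by aldol addition and E1cB dehydration (any flavanone formed alongside is also converted in step 17).

Step 17
Reactants: 26 (2E)-1-[2,4-bis(benzyloxy)-6-hydroxyphenyl]-3-{(2R,3S)-7-(benzyloxy)-2-[4-(benzyloxy)-3-methoxyphenyl]-3-[(benzyloxy)methyl]-2,3-dihydro-1-benzofuran-4-yl}prop-2-en-1-one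
Product: 27 5,7-bis(benzyloxy)-2-{(2R,3S)-7-(benzyloxy)-2-[4-(benzyloxy)-3-methoxyphenyl]-3-[(benzyloxy)methyl]-2,3-dihydro-1-benzofuran-4-yl}-4H-chromen-4-one
Conditions: I2 (10 mol %), DMSO, 130 °C
Reagents that add atoms: none
Why: iodine/DMSO oxidative cyclisation of 2'-hydroxychalcones (oxa-Michael closure, then iodination and elimination with DMSO as terminal oxidant) is the standard flavone synthesis and tolerates benzyl ethers.

Step 18
Reactants: 27 5,7-bis(benzyloxy)-2-{(2R,3S)-7-(benzyloxy)-2-[4-(benzyloxy)-3-methoxyphenyl]-3-[(benzyloxy)methyl]-2,3-dihydro-1-benzofuran-4-yl}-4H-chromen-4-one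
Product: 29 5,7-bis(benzyloxy)-2-{(2R,3S)-7-(benzyloxy)-2-[4-(benzyloxy)-3-methoxyphenyl]-3-[(benzyloxy)methyl]-2,3-dihydro-1-benzofuran-4-yl}-3-hydroxy-4H-chromen-4-one, via flavone epoxide 28 (not isolated)
Conditions: dimethyldioxirane, acetone/CH2Cl2, 0 °C to rt; then p-TsOH (cat.), CHCl3, rt
Reagents that add atoms: dimethyldioxirane, CC1(C)OO1
Why: dioxirane epoxidation of the chromone C2=C3 enol ether bond, followed by acid opening toward the oxygen-stabilised C2 cation and loss of the C3 proton, is the established flavone-to-flavonol conversion.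

Step 19
Reactants: 29 5,7-bis(benzyloxy)-2-{(2R,3S)-7-(benzyloxy)-2-[4-(benzyloxy)-3-methoxyphenyl]-3-[(benzyloxy)methyl]-2,3-dihydro-1-benzofuran-4-yl}-3-hydroxy-4H-chromen-4-one
Product: 30 3,5,7-trihydroxy-2-[(2R,3S)-7-hydroxy-2-(4-hydroxy-3-methoxyphenyl)-3-(hydroxymethyl)-2,3-dihydro-1-benzofuran-4-yl]-4H-chromen-4-one
Conditions: H2 (1 atm), Pd(OH)2/C, THF/MeOH, rt
Reagents that add atoms: none
Why: catalytic hydrogenolysis removes the four aryl benzyl ethers and the primary alkyl benzyl ether in one operation and should be stopped as soon as the last one has gone, leaving the flavonol and both stereocentres intact.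

**Compound list**

1 | (benzyloxy)acetaldehyde | O=CCOCc1ccccc1 | starting material
2 | trimethylsilylacetylene | C#C[Si](C)(C)C | starting material
3 | lithium (trimethylsilyl)acetylide | [Li]C#C[Si](C)(C)C | intermediate
4 | rac-1-(benzyloxy)-4-(trimethylsilyl)but-3-yn-2-ol | OC(COCc1ccccc1)C#C[Si](C)(C)C | intermediate
5 | 1-(benzyloxy)-4-(trimethylsilyl)but-3-yn-2-one | O=C(COCc1ccccc1)C#C[Si](C)(C)C | intermediate
6 | (2R)-1-(benzyloxy)-4-(trimethylsilyl)but-3-yn-2-ol | O[C@@H](COCc1ccccc1)C#C[Si](C)(C)C | intermediate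
7 | (2R)-1-(benzyloxy)-4-(trimethylsilyl)but-3-yn-2-yl methanesulfonate | CS(=O)(=O)O[C@@H](COCc1ccccc1)C#C[Si](C)(C)C | intermediate
8 | 4-(benzyloxy)-3-methoxybenzaldehyde (O-benzylvanillin) | COc1cc(C=O)ccc1OCc1ccccc1 | starting material
9 | (aR)-[4-(benzyloxy)-1-(trimethylsilyl)buta-1,2-dien-1-yl](ethyl)zinc | CC[Zn]C([Si](C)(C)C)=[C@]=C([H])COCc1ccccc1 | intermediate
10 | (1R,2S)-1-[4-(benzyloxy)-3-methoxyphenyl]-2-[(benzyloxy)methyl]-4-(trimethylsilyl)but-3-yn-1-ol | COc1cc([C@H](O)[C@H](COCc2ccccc2)C#C[Si](C)(C)C)ccc1OCc1ccccc1 | intermediate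
11 | (1R,2S)-1-[4-(benzyloxy)-3-methoxyphenyl]-2-[(benzyloxy)methyl]but-3-yn-1-ol | COc1cc([C@H](O)[C@H](COCc2ccccc2)C#C)ccc1OCc1ccccc1 | intermediate
12 | sodium (1R,2S)-1-[4-(benzyloxy)-3-methoxyphenyl]-2-[(benzyloxy)methyl]but-3-yn-1-olate | COc1cc([C@H]([O-])[C@H](COCc2ccccc2)C#C)ccc1OCc1ccccc1.[Na+] | intermediate
13 | 2-{(1R,2S)-1-[4-(benzyloxy)-3-methoxyphenyl]-2-[(benzyloxy)methyl]but-3-yn-1-yloxy}-N-methoxy-N-methylacetamide | COc1cc([C@H](OCC(=O)N(C)OC)[C@H](COCc2ccccc2)C#C)ccc1OCc1ccccc1 | intermediate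
14 | 1-{(1R,2S)-1-[4-(benzyloxy)-3-methoxyphenyl]-2-[(benzyloxy)methyl]but-3-yn-1-yloxy}but-3-en-2-one | COc1cc([C@H](OCC(=O)C=C)[C@H](COCc2ccccc2)C#C)ccc1OCc1ccccc1 | intermediate
15 | (1Z)-1-{(1R,2S)-1-[4-(benzyloxy)-3-methoxyphenyl]-2-[(benzyloxy)methyl]but-3-yn-1-yloxy}-2-(tert-butyldimethylsilyloxy)buta-1,3-diene | COc1cc([C@H](O/C=C(\O[Si](C)(C)C(C)(C)C)C=C)[C@H](COCc2ccccc2)C#C)ccc1OCc1ccccc1 | intermediate
16 | lithium acetylide of 15 (lithium at the alkyne terminus; 3S,4R as a but-1-yn-1-ide) | COc1cc([C@H](O/C=C(\O[Si](C)(C)C(C)(C)C)C=C)[C@H](COCc2ccccc2)C#C[Li])ccc1OCc1ccccc1 | intermediate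
17 | methyl (4S,5R)-5-[4-(benzyloxy)-3-methoxyphenyl]-4-[(benzyloxy)methyl]-5-{[(1Z)-2-(tert-butyldimethylsilyloxy)buta-1,3-dien-1-yl]oxy}pent-2-ynoate | COc1cc([C@H](O/C=C(\O[Si](C)(C)C(C)(C)C)C=C)[C@H](COCc2ccccc2)C#CC(=O)OC)ccc1OCc1ccccc1 | intermediate
18 | methyl (2R,3S)-2-[4-(benzyloxy)-3-methoxyphenyl]-3-[(benzyloxy)methyl]-7-(tert-butyldimethylsilyloxy)-2,3,5,7a-tetrahydro-1-benzofuran-4-carboxylate (C7a not defined) | COc1cc([C@@H]2OC3C(O[Si](C)(C)C(C)(C)C)=CCC(C(=O)OC)=C3[C@H]2COCc2ccccc2)ccc1OCc1ccccc1 | intermediate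
19 | methyl (2R,3S)-2-[4-(benzyloxy)-3-methoxyphenyl]-3-[(benzyloxy)methyl]-7-(tert-butyldimethylsilyloxy)-2,3-dihydro-1-benzofuran-4-carboxylate | COc1cc([C@@H]2Oc3c(O[Si](C)(C)C(C)(C)C)ccc(C(=O)OC)c3[C@H]2COCc2ccccc2)ccc1OCc1ccccc1 | intermediate
20 | caesium (2R,3S)-2-[4-(benzyloxy)-3-methoxyphenyl]-3-[(benzyloxy)methyl]-4-(methoxycarbonyl)-2,3-dihydro-1-benzofuran-7-olate | COc1cc([C@@H]2Oc3c([O-])ccc(C(=O)OC)c3[C@H]2COCc2ccccc2)ccc1OCc1ccccc1.[Cs+] | intermediate
21 | methyl (2R,3S)-7-(benzyloxy)-2-[4-(benzyloxy)-3-methoxyphenyl]-3-[(benzyloxy)methyl]-2,3-dihydro-1-benzofuran-4-carboxylate | COc1cc([C@@H]2Oc3c(OCc4ccccc4)ccc(C(=O)OC)c3[C@H]2COCc2ccccc2)ccc1OCc1ccccc1 | intermediate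
22 | {(2R,3S)-7-(benzyloxy)-2-[4-(benzyloxy)-3-methoxyphenyl]-3-[(benzyloxy)methyl]-2,3-dihydro-1-benzofuran-4-yl}methanol | COc1cc([C@@H]2Oc3c(OCc4ccccc4)ccc(CO)c3[C@H]2COCc2ccccc2)ccc1OCc1ccccc1 | intermediate
23 | (2R,3S)-7-(benzyloxy)-2-[4-(benzyloxy)-3-methoxyphenyl]-3-[(benzyloxy)methyl]-2,3-dihydro-1-benzofuran-4-carbaldehyde | COc1cc([C@@H]2Oc3c(OCc4ccccc4)ccc(C=O)c3[C@H]2COCc2ccccc2)ccc1OCc1ccccc1 | intermediate
24 | 1-(2,4,6-trihydroxyphenyl)ethanone | CC(=O)c1c(O)cc(O)cc1O | starting material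
25 | 1-[2,4-bis(benzyloxy)-6-hydroxyphenyl]ethanone | CC(=O)c1c(O)cc(OCc2ccccc2)cc1OCc1ccccc1 | intermediate
26 | (2E)-1-[2,4-bis(benzyloxy)-6-hydroxyphenyl]-3-{(2R,3S)-7-(benzyloxy)-2-[4-(benzyloxy)-3-methoxyphenyl]-3-[(benzyloxy)methyl]-2,3-dihydro-1-benzofuran-4-yl}prop-2-en-1-one | COc1cc([C@@H]2Oc3c(OCc4ccccc4)ccc(/C=C/C(=O)c4c(O)cc(OCc5ccccc5)cc4OCc4ccccc4)c3[C@H]2COCc2ccccc2)ccc1OCc1ccccc1 | intermediate
27 | 5,7-bis(benzyloxy)-2-{(2R,3S)-7-(benzyloxy)-2-[4-(benzyloxy)-3-methoxyphenyl]-3-[(benzyloxy)methyl]-2,3-dihydro-1-benzofuran-4-yl}-4H-chromen-4-one | COc1cc([C@@H]2Oc3c(OCc4ccccc4)ccc(-c4cc(=O)c5c(OCc6ccccc6)cc(OCc6ccccc6)cc5o4)c3[C@H]2COCc2ccccc2)ccc1OCc1ccccc1 | intermediate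
28 | 2,3-epoxide of 27 (oxirane across chromone C2–C3; epoxide configuration not defined) | COc1cc([C@@H]2Oc3c(OCc4ccccc4)ccc(C45OC4C(=O)c4c(OCc6ccccc6)cc(OCc6ccccc6)cc4O5)c3[C@H]2COCc2ccccc2)ccc1OCc1ccccc1 | intermediate
29 | 5,7-bis(benzyloxy)-2-{(2R,3S)-7-(benzyloxy)-2-[4-(benzyloxy)-3-methoxyphenyl]-3-[(benzyloxy)methyl]-2,3-dihydro-1-benzofuran-4-yl}-3-hydroxy-4H-chromen-4-one | COc1cc([C@@H]2Oc3c(OCc4ccccc4)ccc(-c4oc5cc(OCc6ccccc6)cc(OCc6ccccc6)c5c(=O)c4O)c3[C@H]2COCc2ccccc2)ccc1OCc1ccccc1 | intermediate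
30 | 3,5,7-trihydroxy-2-[(2R,3S)-7-hydroxy-2-(4-hydroxy-3-methoxyphenyl)-3-(hydroxymethyl)-2,3-dihydro-1-benzofuran-4-yl]-4H-chromen-4-one | COc1cc([C@@H]2Oc3c(O)ccc(-c4oc5cc(O)cc(O)c5c(=O)c4O)c3[C@H]2CO)ccc1O | target

**Step count**

Total: 19 steps. Longest linear sequence: 18 steps (steps 1 to 14 and 16 to 19, from (benzyloxy)acetaldehyde); step 15 is a one-step side branch.

**Steps most likely to fail**

First, step 11. The cycloaddition may be slower than desilylation or polymerisation of the dienol ether, or the cyclohexadiene may aromatise by expelling the C7a–O1 alkoxide before DDQ is added. The fallback raises the dienophile to the aldehyde oxidation level. It sets out from 15, which is lithiated as in step 10 (n-BuLi, THF, −78 °C, giving 16) and formylated with DMF (inverse quench into aq. KH2PO4). This gives (4S,5R)-5-[4-(benzyloxy)-3-methoxyphenyl]-4-[(benzyloxy)methyl]-5-{[(1Z)-2-(tert-butyldimethylsilyloxy)buta-1,3-dien-1-yl]oxy}pent-2-ynal F1. This far more electrophilic ynal should cyclise at or below room temperature to the cyclohexadiene carbaldehyde F2. DDQ at 0 °C should then give (2R,3S)-2-[4-(benzyloxy)-3-methoxyphenyl]-3-[(benzyloxy)methyl]-7-(tert-butyldimethylsilyloxy)-2,3-dihydro-1-benzofuran-4-carbaldehyde F3. CsF and BnBr in DMF, by way of the caesium phenoxide F4, bring the material back to the route at 23, so steps 12 to 14 are bypassed.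

Second, step 17. Hydrogen iodide formed at 130 °C may ionise the electron-rich benzylic C2–O1 bond (ring opening or epimerisation at C2) or attack benzyl ethers. The fallback builds the chromone from the ester oxidation level without iodine. It sets out from 21. Acetophenone 25 is converted with LiN(SiMe3)2 (3 equiv, THF, −78 °C) into its dilithium phenoxide-enolate F5, which undergoes Claisen condensation with ester 21 (−78 °C to rt). The product is 1-[2,4-bis(benzyloxy)-6-hydroxyphenyl]-3-{(2R,3S)-7-(benzyloxy)-2-[4-(benzyloxy)-3-methoxyphenyl]-3-[(benzyloxy)methyl]-2,3-dihydro-1-benzofuran-4-yl}propane-1,3-dione F6, the diketone of a Baker–Venkataraman sequence. Cyclodehydration with catalytic p-TsOH in toluene at 60 to 80 °C returns to the route at 27; steps 13, 14 and 16 are then not needed.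

Third, step 19. Hydrogenolysis of the cyclic benzylic aryl ether C2–O1 (opening of ring D) may compete before the slow primary alkyl benzyl ether is cleaved. The fallback replaces hydrogenolysis by Lewis-acid dealkylation. It sets out from 29, which is treated with BCl3 and pentamethylbenzene as cation scavenger in CH2Cl2 at −78 to −20 °C, and arrives directly at 30. It makes no compound outside the list (entry F0).

**Further compounds**

F1 | step 11 | (4S,5R)-5-[4-(benzyloxy)-3-methoxyphenyl]-4-[(benzyloxy)methyl]-5-{[(1Z)-2-(tert-butyldimethylsilyloxy)buta-1,3-dien-1-yl]oxy}pent-2-ynal | COc1cc([C@H](O/C=C(\O[Si](C)(C)C(C)(C)C)C=C)[C@H](COCc2ccccc2)C#CC=O)ccc1OCc1ccccc1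
F2 | step 11 | (2R,3S)-2-[4-(benzyloxy)-3-methoxyphenyl]-3-[(benzyloxy)methyl]-7-(tert-butyldimethylsilyloxy)-2,3,5,7a-tetrahydro-1-benzofuran-4-carbaldehyde (C7a not defined) | COc1cc([C@@H]2OC3C(O[Si](C)(C)C(C)(C)C)=CCC(C=O)=C3[C@H]2COCc2ccccc2)ccc1OCc1ccccc1
F3 | step 11 | (2R,3S)-2-[4-(benzyloxy)-3-methoxyphenyl]-3-[(benzyloxy)methyl]-7-(tert-butyldimethylsilyloxy)-2,3-dihydro-1-benzofuran-4-carbaldehyde | COc1cc([C@@H]2Oc3c(O[Si](C)(C)C(C)(C)C)ccc(C=O)c3[C@H]2COCc2ccccc2)ccc1OCc1ccccc1
F4 | step 11 | caesium (2R,3S)-2-[4-(benzyloxy)-3-methoxyphenyl]-3-[(benzyloxy)methyl]-4-formyl-2,3-dihydro-1-benzofuran-7-olate | COc1cc([C@@H]2Oc3c([O-])ccc(C=O)c3[C@H]2COCc2ccccc2)ccc1OCc1ccccc1.[Cs+]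
F5 | step 17 | dilithium phenoxide-enolate of 1-[2,4-bis(benzyloxy)-6-hydroxyphenyl]ethanone | [Li+].[Li+].C=C([O-])c1c([O-])cc(OCc2ccccc2)cc1OCc1ccccc1
F6 | step 17 | 1-[2,4-bis(benzyloxy)-6-hydroxyphenyl]-3-{(2R,3S)-7-(benzyloxy)-2-[4-(benzyloxy)-3-methoxyphenyl]-3-[(benzyloxy)methyl]-2,3-dihydro-1-benzofuran-4-yl}propane-1,3-dione | COc1cc([C@@H]2Oc3c(OCc4ccccc4)ccc(C(=O)CC(=O)c4c(O)cc(OCc5ccccc5)cc4OCc4ccccc4)c3[C@H]2COCc2ccccc2)ccc1OCc1ccccc1
F0 | step 19 | none | none
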